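**Plan**

1. Retrosynthetic cuts, in order: the C2–OH of the quinone ring back to a methyl ether; the two ring carbonyls (C1, C4) back to a 1,2,4,5-tetramethoxybenzene ring; the acetate C–O bond; the bond between the benzylic CH2 (chain C1) and the acetoxy-bearing CH (chain C2); the aryl–CH2 bond.
2. Enabling feature: chain C2 is an sp3 carbon carrying one O, one H and the undecyl chain, directly bonded to the benzylic C1. It can therefore be C1 of dodecan-1-ol used as an α-oxygenated lithium carbenoid, while the benzylic carbon is delivered from boron; boron is a temporary tether absent from the target, and its C–B bond later becomes the C2–O bond.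
3. The tetraoxygenated six-membered ring with its single C–H maps onto symmetrical 1,2,4,5-tetramethoxybenzene, whose two C–H positions each lie between two methoxy groups.
4. Forward order: aryllithium plus bromomethylboronate gives the benzylic boronate; dodecanol gives the hindered benzoate; the two are joined by lithiation–borylation–oxidation; then acetylation, oxidative demethylation to the 2,5-dimethoxy-1,4-benzoquinone, and selective acid hydrolysis of the methoxy group next to the side chain.
5. Stereochemistry: the single stereocentre is set in the joining step by sBuLi/(–)-sparteine (pro-S hydrogen removed, retention at borylation, inversion in the 1,2-shift, retention in the oxidation, giving R) and is not touched afterwards.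

Key step: step 3

Remark: 1,2,4,5-tetramethoxybenzene, dodecan-1-ol, 2-(bromomethyl)-4,4,5,5-tetramethyl-1,3,2-dioxaborolane (BrCH2Bpin), 2,4,6-triisopropylbenzoic acid and (–)-sparteine are taken as purchased.

**Route**

Step 1
Reactants: 1 1,2,4,5-tetramethoxybenzene
Product: 4 2-(2,3,5,6-tetramethoxybenzyl)-4,4,5,5-tetramethyl-1,3,2-dioxaborolane, via aryllithium 2 (not isolated), via bromomethyl boron ate complex 3 (not isolated)
Conditions: nBuLi, TMEDA, THF, 0 °C → rt; then BrCH2Bpin, –78 °C → rt
Reagents that add atoms: 2-(bromomethyl)-4,4,5,5-tetramethyl-1,3,2-dioxaborolane, BrCB1OC(C)(C)C(C)(C)O1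
Why: Directed ortho-lithiation at the C–H flanked by two methoxy groups, then addition of the aryllithium to boron and a Matteson-type 1,2-aryl shift with loss of bromide, should give the benzylic pinacol boronate; no stereocentre is formed.

Step 2
Reactants: 5 dodecan-1-ol
Product: 6 dodecyl 2,4,6-triisopropylbenzoate
Conditions: 2,4,6-triisopropylbenzoic acid, PPh3, DIAD, THF, 0 °C → rt
Reagents that add atoms: 2,4,6-triisopropylbenzoic acid, CC(C)c1cc(C(C)C)c(C(=O)O)c(C(C)C)c1
Why: Mitsunobu esterification of a primary alcohol should give the hindered ester, which resists carbonyl attack by sBuLi, directs α-lithiation and later serves as the leaving group; no stereocentre is formed.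

Step 3
Reactants: 6 dodecyl 2,4,6-triisopropylbenzoate, 4 2-(2,3,5,6-tetramethoxybenzyl)-4,4,5,5-tetramethyl-1,3,2-dioxaborolane
Product: 10 (2R)-1-(2,3,5,6-tetramethoxyphenyl)tridecan-2-ol, via lithiated ester 7 (not isolated), via boron ate complex 8 (not isolated), via secondary boronic ester 9 (not isolated)
Conditions: sBuLi, (–)-sparteine, Et2O, –78 °C, 5 h; then 4, –78 °C → 35 °C; then NaOH, H2O2, THF/H2O, 0 °C → rt
Reagents that add atoms: hydrogen peroxide, OO
Why: sBuLi·(–)-sparteine removes the pro-S hydrogen next to the ester oxygen of 6 to give the configurationally stable (S)-organolithium 7, which adds to the boron of 4 with retention to give ate complex 8; on warming, the benzylic carbon migrates from boron to carbon anti to the departing carboxylate (inversion), forming the CH2–CH bond in (R)-boronic ester 9, whose C–B bond is then oxidised to C–O with retention. The closest known reaction type is lithiation–borylation, the homologation of a boronic ester with a sparteine-complexed lithiated primary alkyl 2,4,6-triisopropylbenzoate through a Matteson-type 1,2-metallate rearrangement, followed by peroxide oxidation. No ring is closed. The new stereocentre is under reagent control by the chiral diamine and is carried through the stereospecific shift and oxidation, so the (R)-alcohol is expected. The step needs selection between the two enantiotopic α-hydrogens and configurational stability of 7 at –78 °C (secured by diamine chelation and the dipole-stabilising hindered ester), carbon migration instead of reversal of ate formation (secured by the good carboxylate leaving group and the high migratory aptitude of a benzylic carbon), and boron complexation in preference to deprotonation of the benzylic CH2 of 4 (addition of an organolithium to a pinacol boronate is the faster process).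

Step 4
Reactants: 10 (2R)-1-(2,3,5,6-tetramethoxyphenyl)tridecan-2-ol
Product: 11 (2R)-1-(2,3,5,6-tetramethoxyphenyl)tridecan-2-yl acetate
Conditions: Ac2O, pyridine, DMAP (cat.), CH2Cl2, rt
Reagents that add atoms: acetic anhydride, CC(=O)OC(C)=O
Why: Nucleophilic-catalysed O-acylation of the secondary alcohol does not touch the C–O bond, so the (R) configuration is retained, and it masks the hydroxyl before the quinone is made.

Step 5
Reactants: 11 (2R)-1-(2,3,5,6-tetramethoxyphenyl)tridecan-2-yl acetate
Product: 12 (2R)-1-(2,5-dimethoxy-3,6-dioxocyclohexa-1,4-dien-1-yl)tridecan-2-yl acetate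
Conditions: (NH4)2Ce(NO3)6, MeCN/H2O, 0 °C
Reagents that add atoms: water, O
Why: Oxidative demethylation of a para-dimethoxy pair through the arene radical cation should give the quinone; because the ring is symmetrical both para pairs lead to the same 2,5-dimethoxy-1,4-benzoquinone, and any 4,5-dimethoxy-1,2-benzoquinone isomer is expected to converge on the same product in step 6.

Step 6
Reactants: 12 (2R)-1-(2,5-dimethoxy-3,6-dioxocyclohexa-1,4-dien-1-yl)tridecan-2-yl acetate
Product: 13 (2R)-1-(2-hydroxy-5-methoxy-3,6-dioxocyclohexa-1,4-dien-1-yl)tridecan-2-yl acetate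
Conditions: 70% aq. HClO4, 1,4-dioxane, rt
Reagents that add atoms: water, O
Why: Acid-catalysed vinylogous ester hydrolysis (addition–elimination of water) is expected to remove the C2 methoxy group, which is wedged between the side chain and the C3 carbonyl and twisted out of conjugation, in preference to the unhindered C5 methoxy group, as in the known monodemethylation of 3-alkyl-2,5-dimethoxy-1,4-benzoquinones, while the alkyl acetate should survive the water-poor acid at room temperature.

**Compound list**

1 | 1,2,4,5-tetramethoxybenzene | COc1cc(OC)c(OC)cc1OC | starting material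
2 | (2,3,5,6-tetramethoxyphenyl)lithium | [Li]c1c(OC)c(OC)cc(OC)c1OC | intermediate
3 | lithium (bromomethyl)(2,3,5,6-tetramethoxyphenyl)(pinacolato)borate | [Li+].BrC[B-]1(c2c(OC)c(OC)cc(OC)c2OC)OC(C)(C)C(C)(C)O1 | intermediate
4 | 2-(2,3,5,6-tetramethoxybenzyl)-4,4,5,5-tetramethyl-1,3,2-dioxaborolane | COc1cc(OC)c(OC)c(CB2OC(C)(C)C(C)(C)O2)c1OC | intermediate
5 | dodecan-1-ol | CCCCCCCCCCCCO | starting material
6 | dodecyl 2,4,6-triisopropylbenzoate | CCCCCCCCCCCCOC(=O)c1c(C(C)C)cc(C(C)C)cc1C(C)C | intermediate
7 | (1S)-1-lithiododecyl 2,4,6-triisopropylbenzoate (as its (–)-sparteine complex) | CCCCCCCCCCC[C@H]([Li])OC(=O)c1c(C(C)C)cc(C(C)C)cc1C(C)C | intermediate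
8 | lithium [(1S)-1-(2,4,6-triisopropylbenzoyloxy)dodecyl](2,3,5,6-tetramethoxybenzyl)(pinacolato)borate | [Li+].CCCCCCCCCCC[C@H]([B-]1(Cc2c(OC)c(OC)cc(OC)c2OC)OC(C)(C)C(C)(C)O1)OC(=O)c1c(C(C)C)cc(C(C)C)cc1C(C)C | intermediate
9 | 2-[(2R)-1-(2,3,5,6-tetramethoxyphenyl)tridecan-2-yl]-4,4,5,5-tetramethyl-1,3,2-dioxaborolane | CCCCCCCCCCC[C@H](Cc1c(OC)c(OC)cc(OC)c1OC)B1OC(C)(C)C(C)(C)O1 | intermediate
10 | (2R)-1-(2,3,5,6-tetramethoxyphenyl)tridecan-2-ol | CCCCCCCCCCC[C@H](Cc1c(OC)c(OC)cc(OC)c1OC)O | intermediate
11 | (2R)-1-(2,3,5,6-tetramethoxyphenyl)tridecan-2-yl acetate | CCCCCCCCCCC[C@H](Cc1c(OC)c(OC)cc(OC)c1OC)OC(C)=O | intermediate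
12 | (2R)-1-(2,5-dimethoxy-3,6-dioxocyclohexa-1,4-dien-1-yl)tridecan-2-yl acetate | CCCCCCCCCCC[C@H](CC1=C(OC)C(=O)C=C(OC)C1=O)OC(C)=O | intermediate
13 | (2R)-1-(2-hydroxy-5-methoxy-3,6-dioxocyclohexa-1,4-dien-1-yl)tridecan-2-yl acetate | CCCCCCCCCCC[C@H](CC1=C(O)C(=O)C=C(OC)C1=O)OC(C)=O | target

**Summary**

Total step count: 6. Longest linear sequence: 5 steps (steps 1, 3, 4, 5, 6 from compound 1; the branch from compound 5 through steps 2, 3, 4, 5, 6 is equally long).

Steps most likely to fail, with fallbacks:

Step 3. What may go wrong: incomplete or poorly enantioselective deprotonation of 6, slow 1,2-migration from the crowded ate complex with reversion to 7 and 4, or deprotonation of the benzylic CH2 of 4 instead of addition to boron. The fallback sets out from aryllithium 2 (made from 1 as in step 1) and comes back to the route at 10. It takes the stereocentre from the chiral pool and forms the aryl–CH2 bond instead. Decylmagnesium bromide with catalytic CuI in THF at –40 °C should open commercial (R)-epichlorohydrin at its terminal epoxide carbon to give (2R)-1-chlorotridecan-2-ol F1. Aqueous NaOH should close this to (2R)-2-undecyloxirane F2. Aryllithium 2 with BF3·OEt2 in THF at –78 °C should then open F2 at its CH2 group and give 10 directly, the stereocentre never being touched.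

Step 6. What may go wrong: attack of water at the wrong methoxy-bearing carbon, over-hydrolysis to the dihydroxyquinone, or acid cleavage of the secondary acetate followed by ring closure of the freed alcohol onto the quinone. The fallback sets out from 12 and comes back at 13. It fixes the regiochemistry by selective methylation instead of selective demethylation. Aqueous NaOH, then acidification, should remove both methyl ethers and the acetate to give 2,5-dihydroxy-3-[(2R)-2-hydroxytridecyl]cyclohexa-2,5-diene-1,4-dione F3. Ac2O in pyridine should convert this to the triacetate (2R)-1-(2,5-diacetoxy-3,6-dioxocyclohexa-1,4-dien-1-yl)tridecan-2-yl acetate F4, so that no free side-chain hydroxyl can cyclise in acid. MeOH with catalytic H2SO4 at room temperature should methanolyse the two labile quinonyl acetates and, by Fischer-type vinylogous esterification, etherify only the unhindered hydroxyl remote from the side chain, leaving the alkyl acetate and giving 13.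

Step 1. What may go wrong: incomplete 1,2-aryl shift from the crowded ate complex 3 (returning 1 on work-up), double lithiation of the ring, or protodeboronation of the electron-rich benzylic boronate during purification. The fallback sets out from aryllithium 2 and comes back at 4. It builds the benzylic carbon first and adds boron last. Paraformaldehyde should convert 2 to (2,3,5,6-tetramethoxyphenyl)methanol F5. Concentrated aqueous HCl at 0 °C should give 3-(chloromethyl)-1,2,4,5-tetramethoxybenzene F6. Miyaura borylation of the benzylic chloride (B2pin2, Pd2(dba)3, tris(4-methoxyphenyl)phosphine, KOAc, toluene, 50 °C) should then give 4.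

Further compounds
F1 | step 3 | (2R)-1-chlorotridecan-2-ol | CCCCCCCCCCC[C@@H](O)CCl
F2 | step 3 | (2R)-2-undecyloxirane | CCCCCCCCCCC[C@@H]1CO1
F3 | step 6 | 2,5-dihydroxy-3-[(2R)-2-hydroxytridecyl]cyclohexa-2,5-diene-1,4-dione | CCCCCCCCCCC[C@H](CC1=C(O)C(=O)C=C(O)C1=O)O
F4 | step 6 | (2R)-1-(2,5-diacetoxy-3,6-dioxocyclohexa-1,4-dien-1-yl)tridecan-2-yl acetate | CCCCCCCCCCC[C@H](CC1=C(OC(C)=O)C(=O)C=C(OC(C)=O)C1=O)OC(C)=O
F5 | step 1 | (2,3,5,6-tetramethoxyphenyl)methanol | COc1cc(OC)c(OC)c(CO)c1OC
F6 | step 1 | 3-(chloromethyl)-1,2,4,5-tetramethoxybenzene | COc1cc(OC)c(OC)c(CCl)c1OC
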